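**Assumption:** andrographolide (bulk isolate of Andrographis paniculata) is taken as a cheap commercial starting material; atom numbers C1–C20 follow the usual andrographolide (labdane) numbering.

**Retrosynthetic overview**
- Andrographolide 1 supplies all 20 carbons, both carbocycles, the lactone and the five ring A/B stereocentres; no C–C bond is made and no permanent ring is built.
- Diene 2 (C11=C12–C13=C14) comes from 1 by loss of the C14 hydroxyl.
- Key disconnection C11–O: 1,2-dioxine 3 comes from 2 and O2 by [4+2] addition, which sets 11R; this temporary dioxine is the only ring formed.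
- Hydroperoxide 4 and then target 5 come from 3 by hydride SN2′ opening of the dioxine (H to C12, C13=C14 restored, O–O cleaved).

**Route**

Step 1
Reactants: 1 andrographolide
Product: 2 14-deoxy-11,12-didehydroandrographolide (3,19-dihydroxy-ent-labda-8(17),11E,13-trien-16,15-olide; ring A/B stereocentres as in 1)
Conditions: neutral Al2O3, pyridine, reflux
Reagents that add atoms: none
Why: Vinylogous E1cB dehydration: H11 (γ to the lactone carbonyl through C12=C13) is removed and the C14 hydroxyl leaves from the extended enolate, giving the conjugated E-diene without touching any retained stereocentre.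

Step 2
Reactants: 2 14-deoxy-11,12-didehydroandrographolide
Product: 3 (11R,14S)-11,14-epidioxy-3,19-dihydroxy-ent-labda-8(17),12-dien-16,15-olide (3,6-dihydro-1,2-dioxine spanning C11 and C14, fused to the lactone at C13–C14, C12=C13 double bond)
Conditions: O2 (1 atm), tetraphenylporphyrin (1 mol%), white LED, CH2Cl2/MeOH 95:5, −20 °C; cold flash chromatography
Reagents that add atoms: dioxygen, O=O
Why: Singlet-oxygen [4+2] cycloaddition across the s-cis diene forms C11–O and C14–O suprafacially; in the preferred rotamer H9 eclipses C11=C12, the face syn to quaternary C10 (C20 methyl, C1 methylene) is shielded, so O2 is predicted to add anti to C10 and set 11R (14S follows), while the 1,1-disubstituted C8=C17 alkene is only a slow ene partner.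

Step 3
Reactants: 3 (11R,14S)-11,14-endoperoxide
Product: 5 14-deoxy-11-hydroxyandrographolide, via C11 hydroperoxide 4 (not isolated)
Conditions: NaBH4 (2.5 equiv), THF/MeOH 4:1, −20 → 0 °C; then sat. aq NH4Cl
Reagents that add atoms: none
Why: Proposed new method: hydride-triggered SN2′ fragmentation of an alkylidene-lactone-fused 1,2-dioxine — borohydride adds 1,4 to C12 (β-carbon of the α-alkylidene lactone), the lactone enolate expels the C14 peroxy oxygen by E1cB to form the C12–H bond and the C13=C14 butenolide, and the resulting C11 hydroperoxide 4 is reduced at O–O only, so C11–O and its 11R configuration are retained; epoxide closure of the β-peroxy enolate is blocked because the in-ring C13–C14–O–O torsion (about 60°) cannot become antiperiplanar; the closest known reaction types are the NaBH4 SN2′ reduction of Morita–Baylis–Hillman acetates and the base-induced Kornblum–DeLaMare cleavage of endoperoxides.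

**Compound list**

1 | andrographolide ((12E,14S)-3,14,19-trihydroxy-ent-labda-8(17),12-dien-16,15-olide) | C=C1CC[C@@H]2[C@](C)(CO)[C@H](O)CC[C@@]2(C)[C@@H]1C/C=C1\[C@H](O)COC1=O | starting material
2 | 14-deoxy-11,12-didehydroandrographolide (11E-diene) | C=C1CC[C@@H]2[C@](C)(CO)[C@H](O)CC[C@@]2(C)[C@@H]1/C=C/C1=CCOC1=O | intermediate
3 | (11R,14S)-11,14-epidioxy-3,19-dihydroxy-ent-labda-8(17),12-dien-16,15-olide (cis-fused dioxine, C9 side chain and C15 cis on the dioxine ring) | C=C1CC[C@@H]2[C@](C)(CO)[C@H](O)CC[C@@]2(C)[C@@H]1[C@@H]1OO[C@@H]2COC(=O)C2=C1 | intermediate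
4 | (11R)-11-hydroperoxy-3,19-dihydroxy-ent-labda-8(17),13-dien-16,15-olide | C=C1CC[C@@H]2[C@](C)(CO)[C@H](O)CC[C@@]2(C)[C@@H]1[C@H](OO)CC1=CCOC1=O | intermediate
5 | 14-deoxy-11-hydroxyandrographolide ((11R)-3,11,19-trihydroxy-ent-labda-8(17),13-dien-16,15-olide) | C=C1CC[C@@H]2[C@](C)(CO)[C@H](O)CC[C@@]2(C)[C@@H]1[C@H](O)CC1=CCOC1=O | target

**Totals**
Total step count: 3. Longest linear sequence: 3 (1 → 2 → 3 → 5).

**Steps most likely to fail**

Step 3 (the proposed new step). Methoxide formed in situ could trigger Kornblum–DeLaMare cleavage to 11-oxo or 14-oxo isomers before hydride reaches C12. The fallback uses known chemistry, sets out from 3 and comes back at 5.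
- Thiourea in MeOH at room temperature reduces only the O–O bond and gives (11R,12E,14S)-11-hydroxyandrographolide F1.
- Ac2O, pyridine and catalytic DMAP at 0 °C give the 3,11,14,19-tetraacetate F2, whose 14-acetate is a Morita–Baylis–Hillman-type allylic acetate.
- NaBH4 in THF/t-BuOH effects the established SN2′ hydride reduction (H to C12, loss of the 14-acetate) to 14-deoxy-11-hydroxyandrographolide 3,11,19-triacetate F3.
- K2CO3 in MeOH at 0 °C removes the three acetates to give 5.

Step 2. The ene reaction of singlet oxygen at C8=C17 may compete with the [4+2] on the acyl-substituted diene, and the facial preference at C11 is only predicted. The fallback sets out from 2 and comes back at 5, replacing steps 2 and 3 by a reagent-controlled sequence.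
- Shi epoxidation of the trans C11=C12 alkene with the L-fructose-derived ketone (the enantiomer of the usual D-fructose catalyst, chosen because the D-catalyst gives R,R epoxides from trans alkenes) uses KHSO5 (as 2KHSO5·KHSO4·K2SO4), K2CO3 and Bu4NHSO4 in MeCN/dimethoxymethane/aqueous buffer at pH 10.5 and 0 °C. It gives (11S,12S)-11,12-epoxy-14-deoxyandrographolide F4. This face is also the one anti to C10, so catalyst and substrate are matched.
- Hydrogenolysis of the alkenyl oxirane with Pd2(dba)3·CHCl3, n-Bu3P, HCO2H and Et3N in dioxane at room temperature delivers hydride to the allylic C12 and leaves the C11–O bond intact, giving 5.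

Step 1. Conversion on alumina can stall, and hot pyridine can degrade the triol. The fallback sets out from 1 and comes back at 2, using an activated leaving group under mild homogeneous conditions.
- 2,2-Dimethoxypropane and pyridinium p-toluenesulfonate in CH2Cl2 give andrographolide 3,19-acetonide F5.
- Ac2O and catalytic DMAP in CH2Cl2 at 0 °C give 14-O-acetylandrographolide 3,19-acetonide F6.
- DBU in toluene at 60 °C effects vinylogous E1cB loss of acetic acid to 14-deoxy-11,12-didehydroandrographolide 3,19-acetonide F7.
- AcOH/H2O 7:3 at room temperature removes the acetonide to give 2.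

**Further compounds**

F1 | step 3 | (11R,12E,14S)-11-hydroxyandrographolide | C=C1CC[C@@H]2[C@](C)(CO)[C@H](O)CC[C@@]2(C)[C@@H]1[C@H](O)/C=C1\[C@H](O)COC1=O
F2 | step 3 | (11R,12E,14S)-11-hydroxyandrographolide 3,11,14,19-tetraacetate | C=C1CC[C@@H]2[C@](C)(COC(C)=O)[C@H](OC(C)=O)CC[C@@]2(C)[C@@H]1[C@H](OC(C)=O)/C=C1\[C@H](OC(C)=O)COC1=O
F3 | step 3 | 14-deoxy-11-hydroxyandrographolide 3,11,19-triacetate (11R) | C=C1CC[C@@H]2[C@](C)(COC(C)=O)[C@H](OC(C)=O)CC[C@@]2(C)[C@@H]1[C@H](OC(C)=O)CC1=CCOC1=O
F4 | step 2 | (11S,12S)-11,12-epoxy-14-deoxyandrographolide | C=C1CC[C@@H]2[C@](C)(CO)[C@H](O)CC[C@@]2(C)[C@@H]1[C@@H]1O[C@H]1C1=CCOC1=O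
F5 | step 1 | andrographolide 3,19-acetonide | C=C1CC[C@@H]2[C@]3(C)COC(C)(C)O[C@@H]3CC[C@@]2(C)[C@@H]1C/C=C1\[C@H](O)COC1=O
F6 | step 1 | 14-O-acetylandrographolide 3,19-acetonide | C=C1CC[C@@H]2[C@]3(C)COC(C)(C)O[C@@H]3CC[C@@]2(C)[C@@H]1C/C=C1\[C@H](OC(C)=O)COC1=O
F7 | step 1 | 14-deoxy-11,12-didehydroandrographolide 3,19-acetonide | C=C1CC[C@@H]2[C@]3(C)COC(C)(C)O[C@@H]3CC[C@@]2(C)[C@@H]1/C=C/C1=CCOC1=O
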